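## Retrosynthetic overview
1. There is only one ring. The 11-membered carbocycle is closed last, at C8–C9, by a Cr/Ni-electrocatalytic coupling of a (Z)-alkenyl iodide with an enal. Alcohol oxidation and desilylation then give the target.
2. The (Z)-2-iodoallyl alcohol (C9–C10) comes from a C10 aldehyde by α-iodo-Wittig olefination and DIBAL. The senecioate is attached to C4–OH after one acid step frees both the diol and the enal.
3. Quaternary C1 and the E-C2=C3 alkene come from an Eschenmoser–Claisen rearrangement of a (3R)-allylic alcohol, with 1,3-chirality transfer.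
4. That alcohol comes from Felkin addition of a geranyl-type (E)-alkenyllithium (made from sulcatone) to a dioxolane aldehyde.
5. The aldehyde comes from (R)-isopropylidene glycerate, which supplies C4. The sequence is methyl ketone, chelation-controlled (E)-alkenylzinc addition (sets C5), acetonide migration, oxidation.

Assumption and locants: ring atoms are C1 (quaternary), C2=C3, C4 (CH–O-ester), C5 (C(Me)OH), C6=C7, C8 (C=O), C9 (C–CH2OH), C10 (=CH) and C11 (CH2). The target is 1S,4R,5R,2E,6E,9Z. The C8 carbinol in 22 is an epimer mixture that does not matter, because it is oxidised in the next step.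

## Route

**Step 1**
Reactants: 1, methyl (4R)-2,2-dimethyl-1,3-dioxolane-4-carboxylate
Product: 2, 1-[(4R)-2,2-dimethyl-1,3-dioxolan-4-yl]ethanone
Conditions: MeNH(OMe)·HCl, MeMgBr (4.5 equiv), THF, −20 → 0 °C, cold NH4Cl quench
Reagents that add atoms: methylmagnesium bromide, C[Mg]Br
Why: This is a one-pot Weinreb amidation and Grignard ketone synthesis, and because the Mg chelate releases the ketone only on quench, over-addition and enolisation of the bought C4 centre are avoided.

**Step 2**
Reactants: 3, 3,3-diethoxyprop-1-yne; 4, ethylene glycol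
Product: 5, 2-ethynyl-1,3-dioxolane
Conditions: p-TsOH (1 mol %), 90 °C, distil off EtOH
Reagents that add atoms: ethylene glycol (4), OCCO
Why: This is an acid-catalysed transacetalisation driven by removing ethanol, and the cyclic acetal is chosen because it simply re-closes if it ionises in the anhydrous-acid step 4.

**Step 3**
Reactants: 2; 5
Product: 6, (2R,3E)-2-[(4R)-2,2-dimethyl-1,3-dioxolan-4-yl]-4-(1,3-dioxolan-2-yl)but-3-en-2-ol
Conditions: 5, Cy2BH, toluene, 0 °C → rt; Et2Zn, −78 °C; then 2, EtZnCl (1.5 equiv), −20 → 0 °C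
Reagents that add atoms: none (H only; all carbon comes from 5)
Why: Syn hydroboration gives the E-alkenyl unit, and after B→Zn exchange the alkenylzinc adds under chelation control, where EtZnCl ties C=O to the α-dioxolane oxygen (Cram chelate) so attack from the C4–H side sets C5 as R (4,5-syn).

**Step 4**
Reactants: 6
Product: 7, [(4R,5R)-5-[(E)-2-(1,3-dioxolan-2-yl)ethenyl]-2,2,5-trimethyl-1,3-dioxolan-4-yl]methanol
Conditions: CSA (3 mol %), CH2Cl2, rt; Et3N quench
Reagents that add atoms: none
Why: This is a thermodynamic acetonide migration to the more substituted trans-dioxolane (gem-dialkyl effect), which frees the primary OH without breaking any C4–O or C5–O bond, so both centres are retained.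

**Step 5**
Reactants: 7
Product: 8, (4S,5R)-5-[(E)-2-(1,3-dioxolan-2-yl)ethenyl]-2,2,5-trimethyl-1,3-dioxolane-4-carbaldehyde (same spatial arrangement; the C4 descriptor changes by CIP priority only)
Conditions: SO3·py, DMSO, i-Pr2NEt, CH2Cl2, 0 °C
Reagents that add atoms: none
Why: The Parikh–Doering oxidation is non-acidic and cold, so the acetals survive and the α-alkoxy aldehyde does not epimerise.

**Step 6**
Reactants: 9, 6-methylhept-5-en-2-one
Product: 10, 6-methylhept-5-en-1-yne
Conditions: LDA, THF, −78 °C; ClP(O)(OEt)2; then LDA (2.3 equiv), −78 °C → rt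
Reagents that add atoms: none
Why: This is the Negishi conversion of a methyl ketone to a terminal alkyne through the kinetic enol phosphate and elimination.

**Step 7**
Reactants: 10
Product: 11, (E)-1-iodo-2,6-dimethylhepta-1,5-diene
Conditions: Me3Al, Cp2ZrCl2 (25 mol %), CH2Cl2, 0 °C → rt; then I2, THF, −30 °C
Reagents that add atoms: trimethylaluminium, C[Al](C)C; iodine, II
Why: Zr-catalysed carboalumination adds Me and Al syn, and iodinolysis with retention fixes the geranyl-type E geometry.

**Step 8**
Reactants: 11; 8
Product: 12, (1R,2E)-1-[(4R,5R)-5-[(E)-2-(1,3-dioxolan-2-yl)ethenyl]-2,2,5-trimethyl-1,3-dioxolan-4-yl]-3,7-dimethylocta-2,6-dien-1-ol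
Conditions: 11, t-BuLi (2 equiv), Et2O, −78 °C; then 8, −78 °C
Reagents that add atoms: none beyond 11
Why: Li–I exchange is followed by non-chelated 1,2-addition under polar Felkin–Anh/Cornforth control, reinforced by quaternary C5, which gives the 3,4-anti alcohol with C3 = R; the minor epimer is removed by chromatography.

**Step 9**
Reactants: 12; 13, N,N-dimethylacetamide dimethyl acetal
Product: 14, (3S)-3-[(E)-2-{(4R,5R)-5-[(E)-2-(1,3-dioxolan-2-yl)ethenyl]-2,2,5-trimethyl-1,3-dioxolan-4-yl}ethenyl]-N,N,3,7-tetramethyloct-6-enamide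
Conditions: 13 (5 equiv), xylenes, 135 °C, MeOH distilled off
Reagents that add atoms: 13, COC(C)(OC)N(C)C
Why: In this neutral Eschenmoser–Claisen [3,3] rearrangement, A(1,3) strain with the Z-methyl holds the dioxolane substituent pseudo-equatorial, so suprafacial C3–O → C1–C11 transfer gives the E-C2=C3 alkene and (S)-C1 (C11 is CH2, so chair and boat give the same result).

**Step 10**
Reactants: 14
Product: 15, the corresponding (3S)-oct-6-enal (C10 aldehyde)
Conditions: Cp2Zr(H)Cl (1.6 equiv), THF, rt, 20 min
Reagents that add atoms: none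
Why: Schwartz reduction of a tertiary amide to the aldehyde is fast, and it spares the acetals and the internal alkenes.

**Step 11**
Reactants: 15; 16, ethyl (triphenylphosphoranylidene)acetate
Product: 17, ethyl (2Z,5S)-2-iodo-5,9-dimethyl-5-[(E)-2-(dioxolanyl as in 14)ethenyl]deca-2,8-dienoate
Conditions: 16, NIS, CH2Cl2, −20 °C, 15 min; then K2CO3 and 15, −20 °C → rt
Reagents that add atoms: 16, CCOC(=O)C=P(c1ccccc1)(c1ccccc1)c1ccccc1; N-iodosuccinimide, O=C1CCC(=O)N1I
Why: The Wittig reaction of the in situ α-iodo stabilised ylide places the ester trans and the iodine cis to C11 (Z), and NIS is consumed before the polyene is added.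

**Step 12**
Reactants: 17
Product: 18, the (2Z,5S)-2-iodo-deca-2,8-dien-1-ol (C9–CH2OH)
Conditions: DIBAL-H (2.5 equiv), CH2Cl2, −78 °C; Rochelle salt
Reagents that add atoms: none
Why: DIBAL performs 1,2-reduction of the enoate, and the alkenyl iodide, acetonide and acetal are inert at −78 °C.

**Step 13**
Reactants: 18
Product: 19, (2E,4R,5R,6E,8S,10Z)-4,5,12-trihydroxy-11-iodo-4,8-dimethyl-8-(4-methylpent-3-enyl)dodeca-2,6,10-trienal
Conditions: AcOH–H2O (4:1), 45 °C
Reagents that add atoms: water, O
Why: A single mild hydrolysis removes both the acetonide and the enal acetal, and the E-γ-hydroxyenal cannot form a lactol or aromatise because C5 is quaternary.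

**Step 14**
Reactants: 19; 20, 3-methylbut-2-enoic (senecioic) acid
Product: 21, the C12 TBS ether and C5-chain (ring C4) senecioate of 19, with the tertiary OH and the enal free
Conditions: TBSCl (1.05 equiv), imidazole, CH2Cl2, −10 °C; then premixed 20/2,4,6-Cl3C6H2COCl/Et3N, DMAP, rt (one pot)
Reagents that add atoms: TBSCl, CC(C)(C)[Si](C)(C)Cl; 20, CC(C)=CC(=O)O
Why: Steric differentiation lets the primary OH silylate first, after which Yamaguchi esterification acylates the only remaining acylable OH (secondary C4; the tertiary C5–OH is inert) without deconjugating the acyl group.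

**Step 15**
Reactants: 21
Product: 22, the 11-membered (2E,6E,9Z)-trien-8-ol (1S,4R,5R; C8 epimers) carrying the C4 senecioate, C5 OH and C9 CH2OTBS
Conditions: CrCl2 (20 mol %), NiCl2·neocuproine (3 mol %), Cp2ZrCl2 (2 equiv), LiCl, n-Bu4NPF6, DMF, undivided cell, Al(+)|Ni foam(−), 3 mA (about 2.5 F/mol), 21 added by syringe pump over 10 h (final 2 mM), rt
Reagents that add atoms: none
Why: Proposed new method: a Cr/Ni-electrocatalytic Nozaki–Hiyama–Kishi macrocyclisation in which the cathode regenerates Cr(II), Ni(0) inserts into C9–I with retention of Z geometry and transmetallates to Cr(III), the alkenyl–Cr adds 1,2 to the tethered enal to form C8–C9, and Cp2ZrCl2 releases Cr from the alkoxide; the current limits the standing Cr(II)/Ni(0) level and the slow feed keeps 21 sub-millimolar, so ring closure outcompetes diene homocoupling and enal pinacolisation. The closest known chemistry is the stoichiometric NHK macrocyclisation and the intermolecular electrochemical NHK coupling; to my knowledge the electrochemical variant has not been applied to closing a medium ring.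

**Step 16**
Reactants: 22
Product: 23, the cross-conjugated C8 dienone (TBS ether)
Conditions: Dess–Martin periodinane, NaHCO3, CH2Cl2, 0 °C
Reagents that add atoms: none
Why: DMP oxidises the bis-allylic secondary alcohol, while the tertiary OH cannot react and the primary OH is masked.

**Step 17**
Reactants: 23
Product: 24, the target (CID15817377)
Conditions: HF·pyridine, pyridine, THF, 0 °C → rt
Reagents that add atoms: none
Why: Buffered fluoride cleaves the primary allylic TBS ether without touching the dienone, the ester or the tertiary alcohol.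

## Compound list
1 | methyl (4R)-2,2-dimethyl-1,3-dioxolane-4-carboxylate | COC(=O)[C@H]1COC(C)(C)O1 | starting material
2 | 1-[(4R)-2,2-dimethyl-1,3-dioxolan-4-yl]ethanone | CC(=O)[C@H]1COC(C)(C)O1 | intermediate
3 | 3,3-diethoxyprop-1-yne | C#CC(OCC)OCC | starting material
4 | ethylene glycol | OCCO | starting material
5 | 2-ethynyl-1,3-dioxolane | C#CC1OCCO1 | intermediate
6 | (2R,3E)-tertiary allylic alcohol, terminal acetonide | C[C@@](O)(/C=C/C1OCCO1)[C@H]2COC(C)(C)O2 | intermediate
7 | (4R,5R)-C4/C5 acetonide, primary alcohol | OC[C@H]1OC(C)(C)O[C@]1(C)/C=C/C2OCCO2 | intermediate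
8 | (4S,5R)-dioxolane-4-carbaldehyde | O=C[C@H]1OC(C)(C)O[C@]1(C)/C=C/C2OCCO2 | intermediate
9 | 6-methylhept-5-en-2-one | CC(=O)CCC=C(C)C | starting material
10 | 6-methylhept-5-en-1-yne | C#CCCC=C(C)C | intermediate
11 | (E)-1-iodo-2,6-dimethylhepta-1,5-diene | CC(C)=CCC/C(C)=C/I | intermediate
12 | (3R)-allylic alcohol (3,4-anti) | CC(C)=CCC/C(C)=C/[C@@H](O)[C@H]1OC(C)(C)O[C@]1(C)/C=C/C2OCCO2 | intermediate
13 | N,N-dimethylacetamide dimethyl acetal | COC(C)(OC)N(C)C | starting material
14 | (S)-C1 quaternary dimethylamide | CC(C)=CCC[C@](CC(=O)N(C)C)(C)/C=C/[C@H]1OC(C)(C)O[C@]1(C)/C=C/C2OCCO2 | intermediate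
15 | C10 aldehyde | CC(C)=CCC[C@](CC=O)(C)/C=C/[C@H]1OC(C)(C)O[C@]1(C)/C=C/C2OCCO2 | intermediate
16 | ethyl (triphenylphosphoranylidene)acetate | CCOC(=O)C=P(c1ccccc1)(c1ccccc1)c1ccccc1 | starting material
17 | (Z)-α-iodoenoate | CC(C)=CCC[C@](C/C=C(\I)C(=O)OCC)(C)/C=C/[C@H]1OC(C)(C)O[C@]1(C)/C=C/C2OCCO2 | intermediate
18 | (Z)-2-iodoallylic alcohol | CC(C)=CCC[C@](C/C=C(\I)CO)(C)/C=C/[C@H]1OC(C)(C)O[C@]1(C)/C=C/C2OCCO2 | intermediate
19 | triol enal | CC(C)=CCC[C@](C/C=C(\I)CO)(C)/C=C/[C@@H](O)[C@](C)(O)/C=C/C=O | intermediate
20 | 3-methylbut-2-enoic acid | CC(C)=CC(=O)O | starting material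
21 | seco iodide/enal (TBS ether, senecioate) | CC(C)=CCC[C@](C/C=C(\I)CO[Si](C)(C)C(C)(C)C)(C)/C=C/[C@@H](OC(=O)C=C(C)C)[C@](C)(O)/C=C/C=O | intermediate
22 | macrocyclic C8 alcohol (epimers) | CC(C)=CCC[C@]1(C)/C=C/[C@@H](OC(=O)C=C(C)C)[C@](C)(O)/C=C/C(O)/C(CO[Si](C)(C)C(C)(C)C)=C\C1 | intermediate
23 | macrocyclic dienone TBS ether | CC(C)=CCC[C@]1(C)/C=C/[C@@H](OC(=O)C=C(C)C)[C@](C)(O)/C=C/C(=O)/C(CO[Si](C)(C)C(C)(C)C)=C\C1 | intermediate
24 | CID15817377 | CC(C)=CCC[C@]1(C)/C=C/[C@@H](OC(=O)C=C(C)C)[C@](C)(O)/C=C/C(=O)/C(CO)=C\C1 | target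

## Totals and risks
Total steps: 17. Longest linear sequence: 14 (steps 1, 3, 4, 5, 8–17).

The three steps most likely to fail:
1. **Step 15 (new electrochemical NHK ring closure).** The risks are oligomerisation, proto-deiodination and enal pinacol coupling.
   - Fallback (known chemistry): move the closure to C6=C7.
   - Add a plain vinylzinc in step 3 so that C5 carries a vinyl carbinol.
   - Couple the iodide with acrolein by a conventional stoichiometric CrCl2/cat. NiCl2 reaction and oxidise to the vinyl ketone.
   - Close the ring by ring-closing metathesis with Hoveyda–Grubbs II.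
2. **Step 3 (chelation-controlled alkenylzinc addition to a ketone).** The risks are low conversion and β-chelate leakage that lowers the dr.
3. **Step 8 (Felkin dr at C3, which determines C1).**
   - Fallback: set C3 with hydride rather than carbon.
   - Oxidise the epimer mixture of 12 to the enone with DMP.
   - Reduce with Zn(BH4)2 under chelation control, which gives the 3,4-anti alcohol.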